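| flask | substrate | first nucleophile | second nucleophile | temperature | remark | time |
|---|---|---|---|---|---|---|
| dawn | 10 mM | 0.50 equiv | 2 equiv | 50 °C | the very flask that is asked about, followed so far |  |
| flask | 10 mM | 0.500 equiv | 2.00 equiv | 50 °C |  | 40 min |

dawn run (percent of the substrate charged)

| time / min | target / % | substrate / % |
|---|---|---|
| 1.33 | 23.5 | 41.6 |
| 4.00 | 34.4 | 7.7 |
| 6.00 | 32.3 | 0.5 |
| 10.0 | 29.6 | 1.5 |
| 15.0 | 27.3 | 0 |
| 20.0 | 24.7 | 0.1 |
| 25.0 | 27.2 | 0 |

(each reading ± 1 percentage point)

* target, in percent of the substrate first charged, at 40 min
* what to do for the largest gain in target; "none" if nothing gains more than 2 percentage points (zeta / delta / alpha / epsilon / none)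
* target present, with what was taken out counted in, in percent of the substrate first charged, after delta
* target present, with what was taken out counted in, in percent of the substrate first charged, after alpha

- zeta: at 40 min raise the temperature by 25 K, then wait 80 min
- delta: change nothing and wait 80 min more
- alpha: at 40 min take out 90% of the target then present, then wait 80 min
- epsilon: at 40 min add first nucleophile, 50.0% of the amount charged, then wait 80 min

- target taken out counts as made
- the numbers in the tables scatter with a standard deviation of 1 percentage point
- the earlier runs do not show what temperature does; that part of a forecast is a guess
- additions bring no volume worth counting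

Minutes. Amounts opened the meeting: the bench chemist reported that in the dawn run, this same flask, c(substrate) read 0.5% at 6.00 min, while c(target) read 34.4% at 4.00 min, slid, and averaged 26.4% over the last 3 readings. She took that level as the answer to "now" and read the stopped slide as a two-way change between target and an unseen partner form.

The rate chemist measured the excess over that level: it went from 5.9 percentage points at 6.00 min to 3.2 points at 10.0 min. This gives a rough settling rate of 0.153 min⁻¹, or a half-life of 4.53 min.

The bench chemist then estimated the total target made, assuming that the first reading's target per substrate used, 40.2%, held throughout. Level over total gave 65.6%. The rate chemist put that answer back in: target leaves at the settling rate times the part of it not kept, so she estimated that the partner already held about 0.822% at 1.33 min. That raised the total to 41.6% and gave 63.4%, the kept share: the equilibrium fraction of the target made that stands as target once the level holds.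

Removal makes the remaining pool split again at the kept share, so alpha gains the share taken out times the level times the unkept part, 8.7 points. That gives 35.1%, and 80 min is long against the settling half-life. The meeting put delta at 26.4% and epsilon at no gain, with c(substrate) reading 0% at 25.0 min. Heating stayed a guess, and the meeting chose alpha.

The forecast gave 23%, 14% after delta and 22% after alpha, lower than the meeting on both waits, and also chose alpha, holding that “Removing target protects it from further loss”.

The flask gives 25.8%, 25.8% after delta and 35.2% after alpha, but the best choice is zeta, gaining 13 points against 9.4 points for alpha.

    second nucleophile + intermediate → other capture product (k = 127 M⁻¹ s⁻¹, Ea = 38.0 kJ mol⁻¹)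
    target ⇌ isomer of the product (K = 0.680, k = 0.00107 s⁻¹, Ea = 87.0 kJ mol⁻¹, ΔH = −64.0 kJ mol⁻¹)
    substrate → intermediate (k = 0.0108 s⁻¹, Ea = 82.0 kJ mol⁻¹)
    intermediate → solvolysis product (k = 0.285 s⁻¹, Ea = 74.0 kJ mol⁻¹)
    first nucleophile + intermediate → target (k = 275 M⁻¹ s⁻¹, Ea = 52.0 kJ mol⁻¹)
    2 second nucleophile → homo dimer (k = 1.10 M⁻¹ s⁻¹, Ea = 39.0 kJ mol⁻¹)
    (constants at 50 °C)

The partner is the isomer of the product. This flask holds 25.8% target and 17.5% isomer of the product at 40 min, and the kept share of their sum is 27.5%. The neighbouring flask has 2.00 equiv of first nucleophile, all other charges held. Its target and isomer of the product sum to 81.4%, the kept share of that is 51.6%, and the neighbouring flask holds 48.5% target at 40 min.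

The numbers in the tables come from a simulation with constants of no real substance; scatter was added.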